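A direct plan would take ring A from phloroglucinol A1 as an aryne and close ring C last: four steps (statistical dibenzylation, carbamate, ortho-silylation, triflation) would give the silylaryl triflate A2.
Its aryne would insert into 3-(3,4,5-trimethoxyphenyl)propiolic acid A3 and cyclise to the 5,7-bis(benzyloxy)flavone A4.
The C8 oxygen would then be added on the finished flavone: removal of the 5-benzyl group, Elbs persulfate oxidation to the 5,8-quinol A5, methylation of O8 only, and hydrogenolysis.
Weak step (a): the run-up to A2 would start with a statistical benzylation and pass through a lithiation beside two benzyl ethers, four steps that build nothing of the target.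
Weak step (b): the aryne insertion would need one orientation of addition to an unsymmetrical aryne, acyl transfer ahead of protonation, and 6-endo over 5-exo closure, all in one flask.
Weak step (c): the late persulfate hydroxylation at C8 tends to stop at low conversion, would give an air-sensitive quinol, and would need a methylation that tells O8 from O5, so four steps would serve one methoxy group.

**Retrosynthetic overview**
Ring A would be made last, on a preformed 2-aryl-4-pyranone (rings B and C), by thermal ring expansion of a cyclobutenone cut from squaric acid. The key disconnections are C8–C8a (addition of the C6-lithiated pyranone to a semisquarate) and C5–C4a (6π closure of a dienylketene onto pyranone C5).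
The feature used is the oxygen pattern of ring A: O5 and O8 para to each other, O7 next to C8, and C6–H between C5 and C7. The ring expansion writes exactly this: ketene carbonyl to C5–OH, O-methylated carbinol carbon to C8–OMe, vinylogous ester carbon to C7–O, unsubstituted alkene carbon to C6–H, pyranone C6=C5 to C8a/C4a.
Ring order: B bought, C from an acid chloride and a methoxyenone, A in the key step; one acid step then frees O7.
The design needs no aryne precursor, no regiochemical choice in the annulation, and no oxidation or selective methylation on the flavone: O8 is methylated while it is the only oxygen nucleophile present, and O5 is born free.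

Key step: step 4

Assumption: 1, 2 and 5 are taken as commercial; tert-butyl is chosen for O7 because it leaves as isobutene under acid that spares the four methyl ethers.

**Step 1**
Reactants: 1 3,4,5-trimethoxybenzoyl chloride; 2 (E)-4-methoxybut-3-en-2-one
Product: 4 2-(3,4,5-trimethoxyphenyl)-4H-pyran-4-one, via methoxyenedione 3 (not isolated)
Conditions: 2 (2.0 equiv), LiN(SiMe3)2 (2.0 equiv), THF, −78 °C; 1 (1.0 equiv), −78 to 0 °C; aq work-up; then CF3CO2H (cat.), toluene, rt
Reagents that add atoms: none
Why: Claisen-type C-acylation of the kinetic lithium enolate of the methoxyenone (the second equivalent of enolate takes the acidic diketone proton), then acid-catalysed 6-endo addition–elimination of the enol oxygen at the methoxy-bearing carbon with loss of methanol, the known γ-pyranone synthesis from acid chlorides; the product has no enolisable hydrogen, which suits step 3.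

**Step 2**
Reactants: 5 di-tert-butyl squarate
Product: 7 3-tert-butoxycyclobut-3-ene-1,2-dione, via hydroxycyclobutenone 6 (not isolated)
Conditions: LiAlH(O-t-Bu)3 (1.1 equiv), THF, −20 °C; cold aq work-up, crude into CH2Cl2; then (CF3CO)2O (1.2 equiv), 2,6-lutidine (2.5 equiv), −78 to 0 °C; aq NaHCO3
Reagents that add atoms: none
Why: The bulky hydride reduces one carbonyl only; trifluoroacetylation of the hydroxyl and ionisation give an alkoxy-stabilised cyclobutenyl cation that sheds the tert-butyl group of the oxygen at the far end of the allyl system as isobutene (the known reduction and 1,3-transposition route from squarate diesters to semisquarates), and the cold buffered medium should keep the remaining tert-butyl vinylogous ester.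

**Step 3**
Reactants: 4 2-(3,4,5-trimethoxyphenyl)-4H-pyran-4-one; 7 3-tert-butoxycyclobut-3-ene-1,2-dione
Product: 10 3-tert-butoxy-4-methoxy-4-[4-oxo-6-(3,4,5-trimethoxyphenyl)-4H-pyran-2-yl]cyclobut-2-en-1-one (racemic), via 6-lithiopyranone 8 (not isolated), via lithium alkoxide 9 (not isolated)
Conditions: lithium 2,2,6,6-tetramethylpiperidide (1.1 equiv, made from n-BuLi and the amine), THF, −78 °C, 20 min; 7 (1.2 equiv), −78 °C; MeOTf (1.3 equiv), −78 to 0 °C; aq NaHCO3
Reagents that add atoms: methyl trifluoromethanesulfonate, COS(=O)(=O)C(F)(F)F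
Why: Deprotonation at C6, the vinylic C–H next to the ring oxygen (as in the C6 lithiation of uracils and the C2 metalation of 4-quinolones and chromones), then 1,2-addition of the vinyllithium to the ketone-like carbonyl of the semisquarate (the one not deactivated as a vinylogous ester) and O-methylation of the tertiary lithium alkoxide in the flask; the new quaternary centre is racemic and is destroyed in step 4, and any pyranone O-methylation by excess MeOTf should revert on aqueous work-up.

**Step 4**
Reactants: 10 3-tert-butoxy-4-methoxy-4-[4-oxo-6-(3,4,5-trimethoxyphenyl)-4H-pyran-2-yl]cyclobut-2-en-1-one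
Product: 13 7-tert-butoxy-5-hydroxy-8-methoxy-2-(3,4,5-trimethoxyphenyl)-4H-chromen-4-one, via dienylketene 11 (not isolated), via cyclohexadienone 12 (not isolated)
Conditions: degassed toluene (0.02 M), 110 °C, Ar, base-washed glass
Reagents that add atoms: none
Why: Heating opens the cyclobutenone by conrotatory 4π cleavage of the C1–C4 bond, the 4-methoxy donor turning outward so that the pyranonyl group of dienylketene 11 lies cis to the ketene; pyranone C5 (future C4a, the nucleophilic α-carbon of the vinylogous ester) then joins the ketene carbon in a disrotatory 6π electrocyclisation that closes the six-membered ring A at C5–C4a to cyclohexadienone 12, and the C4a hydrogen, now between two carbonyl groups, moves to oxygen to give the phenol. This is the thermal ring expansion of 4-alkenyl- and 4-heteroaryl-4-alkoxycyclobutenones to para-alkoxyphenols (Moore rearrangement), applied here with a γ-pyranone as the unsaturated substituent. The reaction is an isomerisation that fixes every ring-A substituent by connectivity: the ketene carbonyl becomes the free C5 hydroxyl, the methylated carbinol carbon becomes C8–OMe, and the tert-butoxy carbon and its C–H neighbour become C7 and C6. No stereocentre is formed, and the racemic centre of 10 is destroyed. The step needs inward rotation of the pyranonyl group, secured by the strong outward preference of the alkoxy donor at C4, and closure through carbon instead of capture of the ketene by oxygen, secured because O8 is capped as its methyl ether and the pyranone carbonyl oxygen cannot reach the ketene; high dilution should hold back ketene dimerisation.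

**Step 5**
Reactants: 13 7-tert-butoxy-5-hydroxy-8-methoxy-2-(3,4,5-trimethoxyphenyl)-4H-chromen-4-one
Product: 14 5,7-dihydroxy-8-methoxy-2-(3,4,5-trimethoxyphenyl)-4H-chromen-4-one (3',4',5'-trimethoxywogonin)
Conditions: CF3CO2H–CH2Cl2 (1:4), 0 °C to rt, N2 sweep
Reagents that add atoms: none
Why: Acidolysis of the aryl tert-butyl ether by loss of the tert-butyl cation as isobutene; the methyl ethers, the chelated 5-hydroxyl and the pyranone should be stable to trifluoroacetic acid at room temperature, and the gas sweep removes isobutene before it can alkylate C6.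

**Compound list**
1 | 3,4,5-trimethoxybenzoyl chloride | COc1cc(C(=O)Cl)cc(OC)c1OC | starting material
2 | (E)-4-methoxybut-3-en-2-one | CO/C=C/C(C)=O | starting material
3 | (4E)-5-methoxy-1-(3,4,5-trimethoxyphenyl)pent-4-ene-1,3-dione (formed in the flask) | COc1cc(C(=O)CC(=O)/C=C/OC)cc(OC)c1OC | intermediate
4 | 2-(3,4,5-trimethoxyphenyl)-4H-pyran-4-one | COc1cc(-c2cc(=O)cco2)cc(OC)c1OC | intermediate
5 | di-tert-butyl squarate (3,4-di-tert-butoxycyclobut-3-ene-1,2-dione) | CC(C)(C)OC1=C(OC(C)(C)C)C(=O)C1=O | starting material
6 | 2,3-di-tert-butoxy-4-hydroxycyclobut-2-en-1-one (racemic, used crude) | CC(C)(C)OC1=C(OC(C)(C)C)C(O)C1=O | intermediate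
7 | 3-tert-butoxycyclobut-3-ene-1,2-dione | CC(C)(C)OC1=CC(=O)C1=O | intermediate
8 | 2-lithio-6-(3,4,5-trimethoxyphenyl)-4H-pyran-4-one (formed in the flask) | [Li]c1cc(=O)cc(-c2cc(OC)c(OC)c(OC)c2)o1 | intermediate
9 | lithium alkoxide of 3-tert-butoxy-4-hydroxy-4-[4-oxo-6-(3,4,5-trimethoxyphenyl)-4H-pyran-2-yl]cyclobut-2-en-1-one (racemic, formed in the flask) | [Li]OC1(c2cc(=O)cc(-c3cc(OC)c(OC)c(OC)c3)o2)C(OC(C)(C)C)=CC1=O | intermediate
10 | 3-tert-butoxy-4-methoxy-4-[4-oxo-6-(3,4,5-trimethoxyphenyl)-4H-pyran-2-yl]cyclobut-2-en-1-one (racemic) | COC1(c2cc(=O)cc(-c3cc(OC)c(OC)c(OC)c3)o2)C(OC(C)(C)C)=CC1=O | intermediate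
11 | (3Z)-3-tert-butoxy-4-methoxy-4-[4-oxo-6-(3,4,5-trimethoxyphenyl)-4H-pyran-2-yl]buta-1,3-dien-1-one (dienylketene, formed in the flask) | O=C=C/C(OC(C)(C)C)=C(/OC)c1cc(=O)cc(-c2cc(OC)c(OC)c(OC)c2)o1 | intermediate
12 | 7-tert-butoxy-8-methoxy-2-(3,4,5-trimethoxyphenyl)-4aH-chromene-4,5-dione (racemic, formed in the flask) | O=C1C=C(OC(C)(C)C)C(OC)=C2OC(c3cc(OC)c(OC)c(OC)c3)=CC(=O)C12 | intermediate
13 | 7-tert-butoxy-5-hydroxy-8-methoxy-2-(3,4,5-trimethoxyphenyl)-4H-chromen-4-one | COc1cc(-c2cc(=O)c3c(O)cc(OC(C)(C)C)c(OC)c3o2)cc(OC)c1OC | intermediate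
14 | 5,7-dihydroxy-8-methoxy-2-(3,4,5-trimethoxyphenyl)-4H-chromen-4-one (3',4',5'-trimethoxywogonin) | COc1cc(-c2cc(=O)c3c(O)cc(O)c(OC)c3o2)cc(OC)c1OC | target

Total step count: 5. Longest linear sequence: 4 steps (1, 3, 4, 5; step 2 is the second branch).

**Steps most likely to fail**

Step 3. The base may remove a hydrogen next to the carbonyl (C3 or C5) or on ring B instead of C6. The lithiated pyranone may add to unchanged pyranone before it meets the dione. The vinyllithium may displace the tert-butoxy group of 7 by conjugate addition–elimination. Methyl triflate may also alkylate the pyranone carbonyl. The fallback sets out from 4 and comes back at 10. Metalation is separated from addition: deprotonative zincation with lithium 2,2,6,6-tetramethylpiperidide in the presence of ZnCl2·TMEDA (in-situ trap) and iodolysis would give 2-iodo-6-(3,4,5-trimethoxyphenyl)-4H-pyran-4-one F1, on which the site of substitution can be proven. Iodine–magnesium exchange with i-PrMgCl·LiCl at −40 °C and addition of the milder magnesium reagent to 7 would give 3-tert-butoxy-4-hydroxy-4-[4-oxo-6-(3,4,5-trimethoxyphenyl)-4H-pyran-2-yl]cyclobut-2-en-1-one F2. This carbinol would be isolated and methylated under neutral conditions (MeI, Ag2O) to 10.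

Step 4. The dienylketene may reclose or dimerise faster than it cyclises onto the partly aromatic pyranone, and the tert-butyl enol ether may lose isobutene at the temperature the ring opening needs. The fallback sets out from 10 and comes back at 13, and replaces the pericyclic ring expansion by an ionic one. KO-t-Bu in t-BuOH–THF should add to the strained ketone and cleave the C1–C4 bond, the carbanion being a vinylogous enolate of the pyranone. This would give tert-butyl (2E)-3-tert-butoxy-4-methoxy-4-[4-oxo-6-(3,4,5-trimethoxyphenyl)-4H-pyran-2-yl]but-2-enoate F3; tert-butoxide is chosen so that exchange at the enol ether is degenerate. LiN(SiMe3)2 would then regenerate the dienolate, which closes from pyranone C5 onto the ester (Dieckmann-type six-ring closure) and tautomerises to 13.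

Step 2. The hydride may reduce further, or the acid set free may remove the second tert-butyl group and leave water-soluble semisquaric acid. The fallback changes the oxygen substituent and the end-game; it sets out from commercial diisopropyl squarate F4 in place of 5, meets 4 in step 3, and comes back at 14. Reduction with LiAlH(O-t-Bu)3 and transposition with catalytic concentrated HCl in CH2Cl2, which a secondary alkyl group tolerates, would give 3-isopropoxycyclobut-3-ene-1,2-dione F5. Steps 3 and 4 as written would give 3-isopropoxy-4-methoxy-4-[4-oxo-6-(3,4,5-trimethoxyphenyl)-4H-pyran-2-yl]cyclobut-2-en-1-one F6 and then 5-hydroxy-7-isopropoxy-8-methoxy-2-(3,4,5-trimethoxyphenyl)-4H-chromen-4-one F7. BCl3 in CH2Cl2 at −78 to 0 °C would cleave the secondary ether in preference to the methyl ethers to give 14.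

**Further compounds**
F1 | step 3 | 2-iodo-6-(3,4,5-trimethoxyphenyl)-4H-pyran-4-one | COc1cc(-c2cc(=O)cc(I)o2)cc(OC)c1OC
F2 | step 3 | 3-tert-butoxy-4-hydroxy-4-[4-oxo-6-(3,4,5-trimethoxyphenyl)-4H-pyran-2-yl]cyclobut-2-en-1-one (racemic) | OC1(c2cc(=O)cc(-c3cc(OC)c(OC)c(OC)c3)o2)C(OC(C)(C)C)=CC1=O
F3 | step 4 | tert-butyl (2E)-3-tert-butoxy-4-methoxy-4-[4-oxo-6-(3,4,5-trimethoxyphenyl)-4H-pyran-2-yl]but-2-enoate (racemic) | CC(C)(C)OC(=O)/C=C(OC(C)(C)C)\C(OC)c1cc(=O)cc(-c2cc(OC)c(OC)c(OC)c2)o1
F4 | step 2 | diisopropyl squarate (3,4-diisopropoxycyclobut-3-ene-1,2-dione) | CC(C)OC1=C(OC(C)C)C(=O)C1=O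
F5 | step 2 | 3-isopropoxycyclobut-3-ene-1,2-dione | CC(C)OC1=CC(=O)C1=O
F6 | step 2 | 3-isopropoxy-4-methoxy-4-[4-oxo-6-(3,4,5-trimethoxyphenyl)-4H-pyran-2-yl]cyclobut-2-en-1-one (racemic) | COC1(c2cc(=O)cc(-c3cc(OC)c(OC)c(OC)c3)o2)C(OC(C)C)=CC1=O
F7 | step 2 | 5-hydroxy-7-isopropoxy-8-methoxy-2-(3,4,5-trimethoxyphenyl)-4H-chromen-4-one | COc1cc(-c2cc(=O)c3c(O)cc(OC(C)C)c(OC)c3o2)cc(OC)c1OC
A1 | direct plan | phloroglucinol (benzene-1,3,5-triol) | Oc1cc(O)cc(O)c1
A2 | direct plan | 3,5-bis(benzyloxy)-2-(trimethylsilyl)phenyl trifluoromethanesulfonate | C[Si](C)(C)c1c(OCc2ccccc2)cc(OCc2ccccc2)cc1OS(=O)(=O)C(F)(F)F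
A3 | direct plan | 3-(3,4,5-trimethoxyphenyl)prop-2-ynoic acid | COc1cc(C#CC(=O)O)cc(OC)c1OC
A4 | direct plan | 5,7-bis(benzyloxy)-2-(3,4,5-trimethoxyphenyl)-4H-chromen-4-one | COc1cc(-c2cc(=O)c3c(OCc4ccccc4)cc(OCc4ccccc4)cc3o2)cc(OC)c1OC
A5 | direct plan | 7-(benzyloxy)-5,8-dihydroxy-2-(3,4,5-trimethoxyphenyl)-4H-chromen-4-one | COc1cc(-c2cc(=O)c3c(O)cc(OCc4ccccc4)c(O)c3o2)cc(OC)c1OC
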